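# Proposed total synthesis of the cyclic bis(bibenzyl) 22 by oxidative closure of the C–O–D ether

## The problem

Target 22 is an achiral 19-membered cyclic bis(bibenzyl). Its four benzene rings are joined alternately by two diaryl ether oxygens and two ethano bridges (A–O–B, B–CH2CH2–C, C–O–D, D–CH2CH2–A): ring A is 1-methoxy-2-aryloxy-4-alkyl, ring B is para-aryloxy-alkyl, ring C is 4-hydroxy-3-aryloxy-alkyl and ring D is meta-aryloxy-alkyl. There is no stereocenter and no configurationally stable axis, so the difficulty lies in connectivity, regiochemistry and the entropic cost of closing a large ring. The two ether bridges are unequal. The A–O–B oxygen sits para to the carbon substituent of ring B and can be made by nucleophilic aromatic substitution on a para-formyl aryl fluoride. The C–O–D oxygen joins a ring with no activating group (ring D) to the carbon next to a free hydroxyl (ring C), and that chemistry cannot reach it. The free phenol of ring C is oxidizable, the single methyl ether on ring A must survive every unmasking (so protecting groups cannot be removed by Lewis-acidic ether cleavage), and the four benzylic methylenes do not tolerate quinone-type oxidants. The feature that opens the key step is that ring C is a 2-aryloxyphenol: the ring D oxygen is bonded to the ring C carbon adjacent to the hydroxyl-bearing carbon, which is the pattern left when one phenol is oxidized and a second phenol oxygen adds ortho to its OH. That coupling is regiodefined only if ring C carries a leaving group on both ortho carbons and ring D has every ortho and para carbon blocked, so temporary halogens (two Br on ring C, three Cl on ring D) must be carried to the macrocycle and then removed without harming the ethers.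

## Retrosynthesis

**22 from 21.** The last operation removes the auxiliary halogens: one C–Br bond on ring C and three C–Cl bonds on ring D of macrocycle 21 are cut by hydrogenolysis. Nothing else in 21 is reducible under these conditions, so the final step is a pure clean-up. It must run to completion on all four carbon–halogen bonds.

**21 from 19 (key disconnection).** The bond between the ring D oxygen and the ring C carbon ortho to the ring C hydroxyl is cut, which opens the 19-membered ring to seco bisphenol 19. The forward reaction passes through bromo dienone 20. This cut is preferred to its neighbours for two reasons. Closing an ethano bridge would leave the unactivated C–O–D ether to a forcing intermolecular copper coupling next to a free phenol position. Closing at A–O–B would spend the one easy ether bond on the macrocyclization, and the macrocycle has no activating group for it. The chosen cut makes the hardest bond and the ring in one event. The precursor 19 is an open chain of four rings with both phenols free. The forward reaction has to oxidize ring C and not ring D, bond through the ring D oxygen, and outrun oligomerization.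

**19 from 18 and 17.** Two functional-group changes precede the key step and cut no skeletal bond. The methoxymethyl ethers of 18 are removed by acid, which leaves the ring A methyl ether untouched. The two ethano bridges of 18 come from the two olefins of bis-stilbene 17 by diimide reduction, the one hydrogenation method that spares C–Br and C–Cl bonds. Both olefins are saturated before the oxidation so that trivalent thallium meets no alkene.

**17 from 10 and 15.** The B–C bridge is cut at its olefin into aldehyde 10 and phosphonium salt 15 (Wittig). The aldehyde is placed on ring B because the formyl group that activates the fluoride for ether formation is then used directly as the olefination partner. Salt 15 is a four-step derivative of commercial aldehyde 11 (through 12, 13 and 14). Olefin geometry is irrelevant, so the reaction only has to form the C=C bond in the presence of aryl halides and acetals.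

**10 from 8 and 9.** The A–O–B ether is cut at the ring B carbon–oxygen bond into phenol 8 and 4-fluorobenzaldehyde 9 (addition–elimination). Making this ether after the A–D bridge means the A–O–B unit never carries two equivalent benzylic aldehydes, so no differentiation problem arises. The ring D hydroxyl is masked at this stage so that only the ring A phenoxide can react.

**8 from 6 and 4.** The D–A bridge is cut at its olefin into the ring A phosphonium salt 6 and the ring D aldehyde 4. Salt 6 is one step from commercial benzylic alcohol 5 and keeps its phenol free for the next step. Aldehyde 4 comes from commercial 2,4,6-trichlorophenol 1 by acetal protection (2) and lithiation–formylation through aryllithium 3. The only ring hydrogens of 2 are equivalent and each lies between two chlorines, so the substitution pattern of ring D (oxygen meta to the bridge, chlorine on both ortho carbons and the para carbon of the phenol) is fixed without any regiochemical choice. Chlorinating a preformed hydroxy aldehyde three times would depend on complete halogenation of a deactivated ring.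

## Roads not taken

**Alternative 1:** The cut is the bond between ring C and the benzylic carbon of the B–C bridge, taken at the ketone oxidation level. Macrolactone A2 (the ring B arylacetate of the ring C phenol, with the C–O–D ether already in place) would be ionized in CF3SO3H at low temperature. The tethered acyl cation from A2 should acylate ring C para to the released hydroxyl and give macrocyclic deoxybenzoin A1, and the carbonyl would then be reduced away.
- Merits: macrolactonization is among the most dependable macrocyclizations, the phenol is protected by the very bond that rearranges, and no halogens or thallium are needed. In step count and reagent hygiene this road is better than the chosen one.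
- Weak points: an arylacetyl cation readily loses CO, and the resulting para-aryloxybenzyl cation would alkylate the nearest arene. The Fries process is largely dissociative, so ring A (the most electron-rich ring) or a second molecule can capture the acyl group. On ring C itself the carbon ortho to the hydroxyl and the carbon para to the aryloxy group are open. The acyl cation must also reach across the ring to the para carbon.
- Comparison: the C–O–D ether, the hardest bond of 22, still has to be made beforehand by intermolecular coupling on an unactivated ring. The chosen plan offers positional certainty instead: in 19 every competing carbon is blocked, and the ring closure itself makes the difficult ether.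

**Alternative 2:** The cut is the ring A carbon–oxygen bond of the A–O–B ether, with ring A at the cyclohexanone oxidation level. The ring B phenoxide of bromoketone A4 would displace the α-bromide (K2CO3, acetone, dilute) to give macrocyclic 2-aryloxycyclohexanone A3. Ring A would then be dehydrogenated to the phenol and O-methylated, and the benzyl ether on ring C removed.
- Merits: the ring closure is a plain SN2 etherification on an activated halide and needs neither an activated arene nor a heavy metal. As a macrocyclization it is probably more reliable than an oxidative coupling. The diastereomers of A3 are of no consequence.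
- Weak points: an α-bromoketone under carbonate is open to Favorskii rearrangement and elimination. The late aromatization must remove four hydrogens from a macrocycle that has four benzylic methylenes and an α-aryloxy ketone. Three operations follow the ring closure where the chosen plan needs one. Ring A must be built from a non-aromatic precursor, although an arene with the correct oxygen pattern (5) can be bought.
- Comparison: the C–O–D ether is again left to separate chemistry. The chosen plan has the shorter endgame and makes all four rings from commercial arenes.

**Alternative 3:** The cut removes two C–C bonds of ring B, which would be built in the ring-closing step. Heating pyrone ynol ether A6 at high dilution should add the ethynyl ether on the ring A oxygen across C3 and C6 of the 5-substituted 2-pyrone. Loss of CO2 from the primary adduct would give O-isopropyl macrocycle A5, and the isopropyl ether would be cleaved last.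
- Merits: two C–C bonds, an arene and the macrocycle form in one irreversible step. The electronic preference (nucleophilic alkyne terminus to C6 of the pyrone) leads to the required para pattern. The A–O–B ether needs no substitution chemistry. In bond-forming economy of the key step this road is superior.
- Weak points: aryl ethynyl ethers are thermally and hydrolytically delicate. A 5-alkyl-2-pyrone without an acceptor group is a sluggish diene and calls for high temperatures. A cycloaddition through a 19-membered transition state has no enthalpic help, so oligomerization or the regioisomeric (meta-bridged) mode can take over. The precursor A6 needs a longer synthesis than 19, and the C–O–D ether must still be made separately.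
- Comparison: the chosen plan relies on a reaction type already shown for this substrate class and on short, conventional access to its precursor.

Key step: step 13

## Route

Remark on the chemistry: 22 has no stereogenic element, and the olefins of 8, 10 and 17 are carried as E/Z mixtures because all geometries converge in step 11. Compounds 1, 5, 9 and 11 are taken as commercial (5 is also the NaBH4 reduction product of isovanillin).

Step 1
Reactants: 1 trichlorophenol (2,4,6-trichlorophenol)
Product: 2 acetal-protected trichlorophenol, 1,3,5-trichloro-2-(methoxymethoxy)benzene
Conditions: MOMCl, i-Pr2NEt, CH2Cl2, 0 °C → rt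
Reagents that add atoms: chloromethyl methyl ether, COCCl
Why: O-alkylation of the acidic phenol by the reactive α-chloro ether (acetal protection); the methoxymethyl ether withstands amide bases, ylides, K2CO3/DMF and diimide and is later removed by dilute acid without touching C–Cl or C–Br bonds.

Step 2
Reactants: 2 acetal-protected trichlorophenol
Product: 4 ring D aldehyde 2,4,6-trichloro-3-(methoxymethoxy)benzaldehyde, via trichloroaryllithium 3 (not isolated)
Conditions: LiN(i-Pr)2, THF, −78 °C; DMF, −78 → −40 °C; aq. NH4Cl
Reagents that add atoms: N,N-dimethylformamide, CN(C)C=O
Why: Directed lithiation followed by formylation: the two ring hydrogens of 2 are equivalent and each is flanked by two chlorines, so deprotonation can give only aryllithium 3, which is kept at −78 °C to prevent LiCl loss to an aryne and is trapped by DMF.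

Step 3
Reactants: 5 ring A benzylic alcohol (3-hydroxy-4-methoxybenzyl alcohol)
Product: 6 ring A salt (3-hydroxy-4-methoxybenzyl)triphenylphosphonium bromide
Conditions: PPh3·HBr, MeCN, reflux
Reagents that add atoms: triphenylphosphine hydrobromide, [Br-].c1ccc(cc1)[PH+](c1ccccc1)c1ccccc1
Why: One-pot phosphonium salt formation: the electron-rich benzylic alcohol ionizes under HBr and the benzylic electrophile is captured by PPh3, while the phenol is inert and stays free for step 5.

Step 4
Reactants: 6 ring A salt; 4 ring D aldehyde
Product: 8 stilbene phenol 2-methoxy-5-{2-[2,4,6-trichloro-3-(methoxymethoxy)phenyl]ethenyl}phenol (E/Z mixture), via lithium phenoxide ylide 7 (not isolated)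
Conditions: LiN(SiMe3)2 (2.1 equiv), THF, 0 °C; then 4, −78 °C → rt; aq. NH4Cl
Reagents that add atoms: none
Why: Wittig olefination: two equivalents of base give the phenoxide ylide 7, a semistabilized benzylic ylide that adds to the non-enolizable aldehyde 4; the geometry is of no consequence because the olefin is saturated in step 11.

Step 5
Reactants: 8 stilbene phenol; 9 4-fluorobenzaldehyde
Product: 10 diaryl ether aldehyde 4-(2-methoxy-5-{2-[2,4,6-trichloro-3-(methoxymethoxy)phenyl]ethenyl}phenoxy)benzaldehyde (E/Z mixture)
Conditions: K2CO3, DMF, 110 °C
Reagents that add atoms: none
Why: Nucleophilic aromatic substitution by addition–elimination: the ring A phenoxide displaces the fluoride para to the formyl group, while the unactivated trichloroarene and the acetal are inert to carbonate in DMF.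

Step 6
Reactants: 11 dibromo aldehyde (3,5-dibromo-4-hydroxybenzaldehyde)
Product: 12 protected dibromo aldehyde 3,5-dibromo-4-(methoxymethoxy)benzaldehyde
Conditions: MOMCl, i-Pr2NEt, CH2Cl2, 0 °C → rt
Reagents that add atoms: chloromethyl methyl ether, COCCl
Why: Acetal protection of the acidic phenol as in step 1; masking the hydroxyl keeps the later ylide free of a para-phenoxide.

Step 7
Reactants: 12 protected dibromo aldehyde
Product: 13 benzylic alcohol [3,5-dibromo-4-(methoxymethoxy)phenyl]methanol
Conditions: NaBH4, MeOH–THF, 0 °C
Reagents that add atoms: none
Why: Hydride reduction of the aldehyde; aryl bromides and the acetal are untouched by NaBH4.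

Step 8
Reactants: 13 benzylic alcohol
Product: 14 benzylic bromide 1,3-dibromo-5-(bromomethyl)-2-(methoxymethoxy)benzene
Conditions: CBr4, PPh3, CH2Cl2, 0 °C
Reagents that add atoms: carbon tetrabromide, BrC(Br)(Br)Br
Why: Appel bromination through the alkoxyphosphonium ion; the near-neutral conditions preserve the acid-labile acetal, which HBr-based methods would endanger.

Step 9
Reactants: 14 benzylic bromide
Product: 15 ring C salt [3,5-dibromo-4-(methoxymethoxy)benzyl]triphenylphosphonium bromide
Conditions: PPh3, toluene, 90 °C
Reagents that add atoms: triphenylphosphine, c1ccc(cc1)P(c1ccccc1)c1ccccc1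
Why: SN2 quaternization of PPh3 by the benzylic bromide; the salt should precipitate from toluene, and the aryl bromides do not react with the phosphine.

Step 10
Reactants: 15 ring C salt; 10 diaryl ether aldehyde
Product: 17 bis-stilbene, the ring A–O–ring B ether bearing the 2,4,6-trichloro-3-(methoxymethoxy)styryl group on ring A and the 3,5-dibromo-4-(methoxymethoxy)styryl group on ring B (mixture of geometric isomers), via dibromobenzyl ylide 16 (not isolated)
Conditions: LiN(SiMe3)2 (1.05 equiv), THF, −78 → 0 °C; then 10, −78 °C → rt
Reagents that add atoms: none
Why: Wittig olefination: the non-nucleophilic amide base forms ylide 16 without halogen–metal exchange at C–Br, and aldehyde 10 cannot enolize; all geometric isomers are carried on together.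

Step 11
Reactants: 17 bis-stilbene
Product: 18 protected seco bis(bibenzyl) 1,3-dibromo-2-(methoxymethoxy)-5-[2-(4-{2-methoxy-5-[2-(2,4,6-trichloro-3-(methoxymethoxy)phenyl)ethyl]phenoxy}phenyl)ethyl]benzene
Conditions: TsNHNH2 (excess, in portions), NaOAc, DME–H2O, reflux
Reagents that add atoms: none
Why: Diimide reduction: HN=NH generated thermally from the sulfonyl hydrazide delivers H2 to both C=C bonds in a concerted syn transfer and, unlike hydrogenation over palladium, leaves C–Br, C–Cl and the acetals intact.

Step 12
Reactants: 18 protected seco bis(bibenzyl)
Product: 19 seco bisphenol 2,6-dibromo-4-[2-(4-{2-methoxy-5-[2-(2,4,6-trichloro-3-hydroxyphenyl)ethyl]phenoxy}phenyl)ethyl]phenol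
Conditions: HCl (3 M aq.), MeOH–THF, 50 °C
Reagents that add atoms: none
Why: Acid-catalysed acetal cleavage with transfer of the methylene unit to methanol; diaryl ether, aryl methyl ether and aryl halides are stable to dilute HCl.

Step 13
Reactants: 19 seco bisphenol
Product: 21 bromo trichloro macrocycle, the 19-membered ring of 22 carrying Br on ring C ortho to the hydroxyl and Cl on the three carbons of ring D ortho and para to the ether oxygen, via bromo aryloxy dienone 20 (not isolated)
Conditions: Tl(NO3)3·3H2O (2.5 equiv), MeOH–THF, about 1 mM with slow addition of 19, −20 → 0 °C; then Zn dust, AcOH, 0 °C → rt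
Reagents that add atoms: none
Why: The 2,6-dibromo-4-alkylphenol (ring C) exchanges onto trivalent thallium and is oxidized by two electrons to a phenoxonium-type species while Tl(NO3)3 falls to TlNO3; the hydroxyl oxygen of ring D then adds to a bromine-bearing ortho carbon to give the 6-aryloxy-6-bromocyclohexa-2,4-dienone 20, and zinc in acetic acid transfers two electrons to this α-bromo dienone, expels bromide and rearomatizes ring C to the 2-aryloxy-6-bromophenol of 21. The closest known reaction type is the Tl(NO3)3-mediated oxidative coupling of ortho-halogenated phenols to macrocyclic 2-aryloxyphenols with reductive work-up. The 19-membered ring closes end to end by intramolecular O-attack of the tethered phenol on the oxidized ring, so the closure depends on effective molarity and is run at high dilution. No stereocenter results: the quaternary carbon of 20 forms as a racemate and becomes planar again on reduction. Two selectivities are needed, oxidation of ring C rather than ring D and reaction of ring D through oxygen; the para-alkyl dibromophenol has the lower oxidation potential, and the three chlorines of ring D occupy both ortho carbons and the para carbon, so neither C–C coupling nor solvent capture is possible there. The bromines of ring C block ortho C–C coupling and provide the leaving group that lets the dienone return to a phenol. Rings A and B are aryl ethers without a free hydroxyl and are oxidized more slowly than a phenol, and no olefin is left for oxythallation.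

Step 14
Reactants: 21 bromo trichloro macrocycle
Product: 22 target cyclic bis(bibenzyl)
Conditions: H2 (1 atm), 10% Pd/C, Et3N, MeOH–EtOAc, rt
Reagents that add atoms: none
Why: Catalytic hydrogenolysis of the aryl C–Br and the three aryl C–Cl bonds with Et3N as acid scavenger; diaryl ethers, the methyl ether and the phenol are stable under these conditions.

## Compound list

1 | 2,4,6-trichlorophenol | Oc1c(Cl)cc(Cl)cc1Cl | starting material
2 | 1,3,5-trichloro-2-(methoxymethoxy)benzene | COCOc1c(Cl)cc(Cl)cc1Cl | intermediate
3 | [2,4,6-trichloro-3-(methoxymethoxy)phenyl]lithium (not isolated) | [Li]c1c(Cl)cc(Cl)c(OCOC)c1Cl | intermediate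
4 | 2,4,6-trichloro-3-(methoxymethoxy)benzaldehyde | O=Cc1c(Cl)cc(Cl)c(OCOC)c1Cl | intermediate
5 | 3-hydroxy-4-methoxybenzyl alcohol | COc1ccc(CO)cc1O | starting material
6 | (3-hydroxy-4-methoxybenzyl)triphenylphosphonium bromide | COc1ccc(C[P+](c2ccccc2)(c2ccccc2)c2ccccc2)cc1O.[Br-] | intermediate
7 | lithium 2-methoxy-5-[(triphenylphosphoranylidene)methyl]phenolate (not isolated) | COc1ccc(C=P(c2ccccc2)(c2ccccc2)c2ccccc2)cc1[O-].[Li+] | intermediate
8 | 2-methoxy-5-{2-[2,4,6-trichloro-3-(methoxymethoxy)phenyl]ethenyl}phenol (E/Z mixture) | COc1ccc(C=Cc2c(Cl)cc(Cl)c(OCOC)c2Cl)cc1O | intermediate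
9 | 4-fluorobenzaldehyde | O=Cc1ccc(F)cc1 | starting material
10 | 4-(2-methoxy-5-{2-[2,4,6-trichloro-3-(methoxymethoxy)phenyl]ethenyl}phenoxy)benzaldehyde (E/Z mixture) | COc1ccc(C=Cc2c(Cl)cc(Cl)c(OCOC)c2Cl)cc1Oc1ccc(C=O)cc1 | intermediate
11 | 3,5-dibromo-4-hydroxybenzaldehyde | O=Cc1cc(Br)c(O)c(Br)c1 | starting material
12 | 3,5-dibromo-4-(methoxymethoxy)benzaldehyde | COCOc1c(Br)cc(C=O)cc1Br | intermediate
13 | [3,5-dibromo-4-(methoxymethoxy)phenyl]methanol | COCOc1c(Br)cc(CO)cc1Br | intermediate
14 | 1,3-dibromo-5-(bromomethyl)-2-(methoxymethoxy)benzene | COCOc1c(Br)cc(CBr)cc1Br | intermediate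
15 | [3,5-dibromo-4-(methoxymethoxy)benzyl]triphenylphosphonium bromide | COCOc1c(Br)cc(C[P+](c2ccccc2)(c2ccccc2)c2ccccc2)cc1Br.[Br-] | intermediate
16 | {[3,5-dibromo-4-(methoxymethoxy)phenyl]methylidene}triphenylphosphorane (not isolated) | COCOc1c(Br)cc(C=P(c2ccccc2)(c2ccccc2)c2ccccc2)cc1Br | intermediate
17 | bis-stilbene: 1,3-dibromo-2-(methoxymethoxy)-5-[2-(4-{2-methoxy-5-[2-(2,4,6-trichloro-3-(methoxymethoxy)phenyl)ethenyl]phenoxy}phenyl)ethenyl]benzene (mixture of geometric isomers) | COc1ccc(C=Cc2c(Cl)cc(Cl)c(OCOC)c2Cl)cc1Oc1ccc(C=Cc2cc(Br)c(OCOC)c(Br)c2)cc1 | intermediate
18 | 1,3-dibromo-2-(methoxymethoxy)-5-[2-(4-{2-methoxy-5-[2-(2,4,6-trichloro-3-(methoxymethoxy)phenyl)ethyl]phenoxy}phenyl)ethyl]benzene | COc1ccc(CCc2c(Cl)cc(Cl)c(OCOC)c2Cl)cc1Oc1ccc(CCc2cc(Br)c(OCOC)c(Br)c2)cc1 | intermediate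
19 | seco bisphenol: 2,6-dibromo-4-[2-(4-{2-methoxy-5-[2-(2,4,6-trichloro-3-hydroxyphenyl)ethyl]phenoxy}phenyl)ethyl]phenol | COc1ccc(CCc2c(Cl)cc(Cl)c(O)c2Cl)cc1Oc1ccc(CCc2cc(Br)c(O)c(Br)c2)cc1 | intermediate
20 | macrocyclic 6-aryloxy-2,6-dibromo-4-alkylcyclohexa-2,4-dienone (ring C oxidized; racemic at C6; not isolated) | COc1ccc2cc1Oc1ccc(cc1)CCC1=CC(Br)(Oc3c(Cl)cc(Cl)c(c3Cl)CC2)C(=O)C(Br)=C1 | intermediate
21 | bromo trichloro macrocycle (ring C: 6-bromo-2-aryloxyphenol; ring D: 2,4,6-trichloro) | COc1ccc2cc1Oc1ccc(cc1)CCc1cc(Br)c(O)c(c1)Oc1c(Cl)cc(Cl)c(c1Cl)CC2 | intermediate
22 | target cyclic bis(bibenzyl) (achiral) | COc1ccc2cc1Oc1ccc(cc1)CCc1ccc(O)c(c1)Oc1cccc(c1)CC2 | target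

## Step count and risk

Total: 14 steps. Longest linear sequence: 9 steps (steps 1, 2, 4, 5, 10, 11, 12, 13, 14; the branch from 11 through steps 6–9 is equally long).

**Step 13 (key step).** Intermolecular coupling to oligomers can compete with ring closure. Methanol can capture the oxidized ring C at its para carbon in place of the ring D oxygen. Over-oxidation of the electron-rich ring A is a further risk. The fallback closes the same ring C carbon–oxygen bond by nucleophilic aromatic substitution; it sets out from aldehyde 10 and returns at target 22.
- Commercial 4-(bromomethyl)-2-fluoro-1-nitrobenzene and PPh3 would give (3-fluoro-4-nitrobenzyl)triphenylphosphonium bromide F1.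
- K2CO3 and 18-crown-6 in CH2Cl2 would generate the stabilized ylide F2 in the presence of 10 and give the fluoronitro bis-stilbene F3.
- Diimide reduction as in step 11, which does not attack nitro groups, would give the fluoronitro bis(bibenzyl) F4, and HCl in MeOH would free the ring D phenol F5.
- K2CO3 in DMF at high dilution would let the ring D phenoxide displace the fluoride ortho to the nitro group. The phenoxide is a weak nucleophile, helped by the ortho-nitro activation and by intramolecularity. The product is the nitro macrocycle F6.
- Hydrogenation over Pd/C with Et3N would reduce the nitro group and remove the three chlorines to give the amino macrocycle F7.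
- Diazotization (NaNO2, H2SO4) to the diazonium hydrogensulfate F8 and hydroxydediazoniation with Cu2O/Cu(NO3)2 in water would give 22.

**Step 4.** Olefination may be slow or incomplete because the doubly deprotonated salt is poorly soluble and the carbonyl of 4 is flanked by two chlorines. The fallback masks the phenol so that a neutral ylide is used; it sets out from 6 and returns at 8. Silylation of 6 (TBSCl, imidazole, CH2Cl2) would give {3-[(tert-butyldimethylsilyl)oxy]-4-methoxybenzyl}triphenylphosphonium bromide F9. One equivalent of LiN(SiMe3)2 would give the silyloxy ylide F10, which with 4 should give the silyl stilbene F11. Bu4NF in THF would then release 8.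

**Step 11.** Saturation of the olefin next to the 2,6-dichloroaryl ring may stay incomplete while diimide disproportionates. The fallback removes that olefin by catalytic hydrogenation before any bromine is in the molecule; it sets out from 8 and returns at 18.
- H2 over sulfided Pt/C in EtOAc, which spares aryl chlorides, would give the bibenzyl phenol F12.
- K2CO3 in DMF with 9 would give the bibenzyl aldehyde F13.
- Ylide 16 (from 15) would give the mono-stilbene F14.
- The remaining unhindered olefin of F14 would be reduced with diimide to 18.

**Step 14.** Hydrogenolysis of the hindered C–Cl bonds may stall as halide salts foul the catalyst, leaving partially dechlorinated material. The fallback replaces heterogeneous hydrogenolysis by homogeneous hydride transfer (PdCl2(dppf), NaBH4, TMEDA, THF), which proceeds by oxidative addition of each carbon–halogen bond to zerovalent palladium and hydride delivery. It sets out from 21 and returns at 22 and makes no new compound (F0).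

## Further compounds

F1 | step 13 | (3-fluoro-4-nitrobenzyl)triphenylphosphonium bromide | [O-][N+](=O)c1ccc(C[P+](c2ccccc2)(c2ccccc2)c2ccccc2)cc1F.[Br-]
F2 | step 13 | [(3-fluoro-4-nitrophenyl)methylidene]triphenylphosphorane | [O-][N+](=O)c1ccc(C=P(c2ccccc2)(c2ccccc2)c2ccccc2)cc1F
F3 | step 13 | fluoronitro bis-stilbene (mixture of geometric isomers) | COc1ccc(C=Cc2c(Cl)cc(Cl)c(OCOC)c2Cl)cc1Oc1ccc(C=Cc2ccc([N+](=O)[O-])c(F)c2)cc1
F4 | step 13 | fluoronitro bis(bibenzyl) with protected ring D phenol | COc1ccc(CCc2c(Cl)cc(Cl)c(OCOC)c2Cl)cc1Oc1ccc(CCc2ccc([N+](=O)[O-])c(F)c2)cc1
F5 | step 13 | fluoronitro bis(bibenzyl) with free ring D phenol | COc1ccc(CCc2c(Cl)cc(Cl)c(O)c2Cl)cc1Oc1ccc(CCc2ccc([N+](=O)[O-])c(F)c2)cc1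
F6 | step 13 | nitro trichloro macrocycle | COc1ccc2cc1Oc1ccc(cc1)CCc1ccc([N+](=O)[O-])c(c1)Oc1c(Cl)cc(Cl)c(c1Cl)CC2
F7 | step 13 | amino macrocycle | COc1ccc2cc1Oc1ccc(cc1)CCc1ccc(N)c(c1)Oc1cccc(c1)CC2
F8 | step 13 | macrocyclic arenediazonium hydrogensulfate | COc1ccc2cc1Oc1ccc(cc1)CCc1ccc([N+]#N)c(c1)Oc1cccc(c1)CC2.OS(=O)(=O)[O-]
F9 | step 4 | {3-[(tert-butyldimethylsilyl)oxy]-4-methoxybenzyl}triphenylphosphonium bromide | COc1ccc(C[P+](c2ccccc2)(c2ccccc2)c2ccccc2)cc1O[Si](C)(C)C(C)(C)C.[Br-]
F10 | step 4 | ({3-[(tert-butyldimethylsilyl)oxy]-4-methoxyphenyl}methylidene)triphenylphosphorane | COc1ccc(C=P(c2ccccc2)(c2ccccc2)c2ccccc2)cc1O[Si](C)(C)C(C)(C)C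
F11 | step 4 | tert-butyldimethylsilyl ether of stilbene phenol 8 (E/Z mixture) | COc1ccc(C=Cc2c(Cl)cc(Cl)c(OCOC)c2Cl)cc1O[Si](C)(C)C(C)(C)C
F12 | step 11 | 2-methoxy-5-{2-[2,4,6-trichloro-3-(methoxymethoxy)phenyl]ethyl}phenol | COc1ccc(CCc2c(Cl)cc(Cl)c(OCOC)c2Cl)cc1O
F13 | step 11 | 4-(2-methoxy-5-{2-[2,4,6-trichloro-3-(methoxymethoxy)phenyl]ethyl}phenoxy)benzaldehyde | COc1ccc(CCc2c(Cl)cc(Cl)c(OCOC)c2Cl)cc1Oc1ccc(C=O)cc1
F14 | step 11 | mono-stilbene with saturated A–D bridge (E/Z mixture) | COc1ccc(CCc2c(Cl)cc(Cl)c(OCOC)c2Cl)cc1Oc1ccc(C=Cc2cc(Br)c(OCOC)c(Br)c2)cc1
F0 | step 14 | none | none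
A1 | alternative 1 | macrocyclic 4-hydroxydeoxybenzoin | COc1ccc2cc1Oc1ccc(cc1)CC(=O)c1ccc(O)c(c1)Oc1cccc(c1)CC2
A2 | alternative 1 | 19-membered ring B arylacetate macrolactone of the ring C phenol | COc1ccc2cc1Oc1ccc(cc1)CC(=O)Oc1ccccc1Oc1cccc(c1)CC2
A3 | alternative 2 | macrocyclic 2-aryloxycyclohexanone (racemic diastereomer mixture) | O=C1CCC2CC1Oc1ccc(cc1)CCc1ccc(OCc3ccccc3)c(c1)Oc1cccc(c1)CC2
A4 | alternative 2 | seco 2-bromo-4-alkylcyclohexanone with free ring B phenol (racemic diastereomer mixture) | O=C1CCC(CCc2cccc(c2)Oc2cc(CCc3ccc(O)cc3)ccc2OCc2ccccc2)CC1Br
A5 | alternative 3 | O-isopropyl macrocycle | COc1ccc2cc1Oc1ccc(cc1)CCc1ccc(OC(C)C)c(c1)Oc1cccc(c1)CC2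
A6 | alternative 3 | seco ethynyl ether with 5-substituted 2-pyrone | C#COc1cc(CCc2cccc(c2)Oc2cc(CCc3ccc(=O)oc3)ccc2OC(C)C)ccc1OC
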